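## Retrosynthetic overview

1. Target = (2R,3R)-pinobanksin 3-O-[(S)-2-methylbutanoate]. The last disconnections are the two ring A benzyl ethers and the C3–O ester bond (Steglich coupling with (S)-2-methylbutanoic acid).
2. Key disconnection (C–O): the C2–O1 bond of ring C, made when the ring A phenol oxygen opens a (2R,3S)-chalcone epoxide at the benzylic carbon with inversion.
3. The epoxide C–O bonds, and with them both ring stereocentres, come from a catalytic asymmetric epoxidation of the unprotected 2'-hydroxychalcone (new step, same flask as the ring closure).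
4. The chalcone comes from a Claisen–Schmidt condensation of 4',6'-di-O-benzyl-2',4',6'-trihydroxyacetophenone with benzaldehyde (the only C–C bond made).
5. Ring order: rings A and B are bought as aromatics; ring C is the only ring formed (step 3).

The sense of induction in step 3 is not assigned in advance; the first run shows which of the two mirror-image N,N'-dioxide ligands is needed to deliver the (2R,3S)-epoxide.

## Route

**Step 1**
Reactants: 1 2',4',6'-trihydroxyacetophenone (sold as the monohydrate)
Product: 2 1-[2,4-bis(benzyloxy)-6-hydroxyphenyl]ethan-1-one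
Conditions: BnBr (2.1 equiv), K2CO3 (2.2 equiv), DMF, 0 °C to rt
Reagents that add atoms: benzyl bromide, BrCc1ccccc1
Why: Williamson ether synthesis: the 4-hydroxyl and one 2-hydroxyl are alkylated, while the remaining ortho-hydroxyl is locked in a hydrogen bond to the ketone, is the least reactive and stays free with two equivalents of BnBr; no stereocentre is involved.

**Step 2**
Reactants: 2 1-[2,4-bis(benzyloxy)-6-hydroxyphenyl]ethan-1-one; 3 benzaldehyde
Product: 4 (2E)-1-[2,4-bis(benzyloxy)-6-hydroxyphenyl]-3-phenylprop-2-en-1-one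
Conditions: KOH (50% aq), EtOH, rt, 24–48 h; then dilute HCl
Reagents that add atoms: none
Why: Claisen–Schmidt (crossed aldol) condensation: the methyl ketone enolate adds to non-enolisable benzaldehyde and E1cB loss of water gives the conjugated E-enone; benzyl ethers are inert to base and no stereocentre is formed.

**Step 3**
Reactants: 4 (2E)-1-[2,4-bis(benzyloxy)-6-hydroxyphenyl]-3-phenylprop-2-en-1-one
Product: 6 (2R,3R)-5,7-bis(benzyloxy)-3-hydroxy-2-phenyl-2,3-dihydro-4H-chromen-4-one, via (2R,3S)-epoxy ketone 5 (not isolated)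
Conditions: Sc(OTf)3 (5 mol%), bicyclic-proline-derived N,N'-dioxide ligand RaPr2 with 2,6-diisopropylanilide arms (5 mol%, enantiomer giving (2R,3S)-5), 30% aq H2O2 (1.5 equiv), THF, 30 °C; then p-TsOH·H2O (20 mol%), 40 °C, same flask
Reagents that add atoms: hydrogen peroxide, OO
Why: Proposed new method: chelation-controlled asymmetric epoxidation of an unprotected 2'-hydroxychalcone followed by acid-triggered 6-endo epoxide opening in one flask; the 2'-OH/C=O pair binds the chiral N,N'-dioxide–Sc(OTf)3 complex (trivalent scandium) as a rigid bidentate unit, so the s-cis enone sits in the ligand pocket and no free phenoxide is present to deactivate the enone or start base-induced aurone formation; the scandium-bound hydroperoxide adds to the β-carbon and the scandium enolate closes the (2R,3S)-epoxide 5, which sets both C–O stereocentres under catalyst control; p-TsOH then lets the phenol oxygen open the epoxide at the benzylic carbon with inversion (C2–O1 bond, ring C), which gives the 2,3-trans (2R,3R) product; the closest known reactions are the N,N'-dioxide–Sc(OTf)3/H2O2 epoxidation of simple chalcones (Weitz–Scheffer type) and the acid-mediated cyclisation of 2'-O-protected chalcone epoxides to trans-dihydroflavonols.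

**Step 4**
Reactants: 6 (2R,3R)-5,7-bis(benzyloxy)-3-hydroxy-2-phenyl-2,3-dihydro-4H-chromen-4-one; 7 (2S)-2-methylbutanoic acid
Product: 8 (2R,3R)-5,7-bis(benzyloxy)-4-oxo-2-phenyl-3,4-dihydro-2H-chromen-3-yl (2S)-2-methylbutanoate
Conditions: 7 (1.5 equiv), DCC (1.6 equiv), DMAP (0.2 equiv), CH2Cl2, 0 °C to rt
Reagents that add atoms: none
Why: Steglich esterification: DCC activates the acid and DMAP transfers the acyl group to the only free hydroxyl (C3–OH); no bond at C2 or C3 is broken, so the (2R,3R) centres are kept, and the α-centre of the acid is kept under these mild conditions.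

**Step 5**
Reactants: 8 (2R,3R)-5,7-bis(benzyloxy)-4-oxo-2-phenyl-3,4-dihydro-2H-chromen-3-yl (2S)-2-methylbutanoate
Product: 9 (2R,3R)-5,7-dihydroxy-4-oxo-2-phenyl-3,4-dihydro-2H-chromen-3-yl (2S)-2-methylbutanoate
Conditions: H2 (1 atm), 10% Pd/C, EtOAc, rt
Reagents that add atoms: none
Why: Catalytic hydrogenolysis of the two aryl benzyl ethers under neutral conditions; the alkyl ester, the ketone and the C2–O1 bond stay intact at room temperature and 1 atm, and no stereocentre is touched.

## Compound list

1 | 2',4',6'-trihydroxyacetophenone | CC(=O)c1c(O)cc(O)cc1O | starting material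
2 | 1-[2,4-bis(benzyloxy)-6-hydroxyphenyl]ethan-1-one | CC(=O)c1c(O)cc(OCc2ccccc2)cc1OCc1ccccc1 | intermediate
3 | benzaldehyde | O=Cc1ccccc1 | starting material
4 | (2E)-1-[2,4-bis(benzyloxy)-6-hydroxyphenyl]-3-phenylprop-2-en-1-one | O=C(/C=C/c1ccccc1)c1c(O)cc(OCc2ccccc2)cc1OCc1ccccc1 | intermediate
5 | [2,4-bis(benzyloxy)-6-hydroxyphenyl][(2R,3S)-3-phenyloxiran-2-yl]methanone | O=C(c1c(O)cc(OCc2ccccc2)cc1OCc1ccccc1)[C@@H]1O[C@H]1c1ccccc1 | intermediate
6 | (2R,3R)-5,7-bis(benzyloxy)-3-hydroxy-2-phenyl-2,3-dihydro-4H-chromen-4-one | O[C@H]1C(=O)c2c(OCc3ccccc3)cc(OCc3ccccc3)cc2O[C@@H]1c1ccccc1 | intermediate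
7 | (2S)-2-methylbutanoic acid | CC[C@H](C)C(=O)O | starting material
8 | (2R,3R)-5,7-bis(benzyloxy)-4-oxo-2-phenyl-3,4-dihydro-2H-chromen-3-yl (2S)-2-methylbutanoate | CC[C@H](C)C(=O)O[C@H]1C(=O)c2c(OCc3ccccc3)cc(OCc3ccccc3)cc2O[C@@H]1c1ccccc1 | intermediate
9 | (2R,3R)-5,7-dihydroxy-4-oxo-2-phenyl-3,4-dihydro-2H-chromen-3-yl (2S)-2-methylbutanoate | CC[C@H](C)C(=O)O[C@H]1C(=O)c2c(O)cc(O)cc2O[C@@H]1c1ccccc1 | target

Compounds 1, 3 and 7 and the reagent benzyl bromide are inexpensive catalogue chemicals.

## Step count and risk

Total step count: 5. Longest linear sequence: 5 steps (1 → 2 → 4 → 6 → 8 → 9).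

The three steps most likely to fail:

**Step 3 (the proposed new step).** The risks are:
- slow epoxidation of the twisted, hydrogen-bonded enone;
- Lewis-acid oxa-Michael closure of 4 to the racemic flavanone;
- partial ionisation at the benzylic carbon giving some 2,3-cis isomer, or aroyl migration;
- an unproven level of induction (6 is expected to be crystalline, so one recrystallisation is planned to raise the ee).

The fallback uses known chemistry and sets out from 4. MOMCl, NaH, DMF, 0 °C caps the 2'-hydroxyl to give (2E)-1-[2,4-bis(benzyloxy)-6-(methoxymethoxy)phenyl]-3-phenylprop-2-en-1-one F1. Juliá–Colonna epoxidation (poly-L-leucine, urea–H2O2, DBU, THF, rt) gives [2,4-bis(benzyloxy)-6-(methoxymethoxy)phenyl][(2R,3S)-3-phenyloxiran-2-yl]methanone F2. HCl in MeOH–THF at 50 °C removes the MOM group and closes ring C with inversion at the benzylic carbon. The fallback comes back to the route at 6.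

**Step 4.** The risks are sluggish acylation of the hindered hydroxyl next to the ketone (N-acylurea formation), DMAP-induced epimerisation at C3 of the α-acyloxy ketone, and partial racemisation of the acid. The fallback sets out from 6 and removes the need for a selective, carbodiimide-driven coupling. H2, 10% Pd/C, EtOAc gives pinobanksin, (2R,3R)-3,5,7-trihydroxy-2-phenyl-2,3-dihydro-4H-chromen-4-one F3. Excess (S)-2-methylbutanoic anhydride in pyridine at 40 °C acylates all three hydroxyls to give (2R,3R)-4-oxo-2-phenyl-3,4-dihydro-2H-chromene-3,5,7-triyl tris[(2S)-2-methylbutanoate] F4. NH4OAc in MeOH at rt then cleaves only the two aryl esters, which are far more labile than the hindered alkyl ester. The fallback comes back to the route at 9, so step 5 is not needed.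

**Step 1.** The risks are mixtures of mono-, di- and tri-O-benzyl products and C-benzylation of the electron-rich ring. The fallback sets out from 1 and replaces selective alkylation by over-protection and selective deprotection. BnBr (3.5 equiv), K2CO3, DMF, 80 °C gives 1-[2,4,6-tris(benzyloxy)phenyl]ethan-1-one F5. MgBr2·OEt2 in toluene at 80 °C then removes one benzyl ether ortho to the carbonyl by chelation. The fallback comes back to the route at 2.

## Further compounds

F1 | step 3 | (2E)-1-[2,4-bis(benzyloxy)-6-(methoxymethoxy)phenyl]-3-phenylprop-2-en-1-one | COCOc1cc(OCc2ccccc2)cc(OCc2ccccc2)c1C(=O)/C=C/c1ccccc1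
F2 | step 3 | [2,4-bis(benzyloxy)-6-(methoxymethoxy)phenyl][(2R,3S)-3-phenyloxiran-2-yl]methanone | COCOc1cc(OCc2ccccc2)cc(OCc2ccccc2)c1C(=O)[C@@H]1O[C@H]1c1ccccc1
F3 | step 4 | (2R,3R)-3,5,7-trihydroxy-2-phenyl-2,3-dihydro-4H-chromen-4-one | O[C@H]1C(=O)c2c(O)cc(O)cc2O[C@@H]1c1ccccc1
F4 | step 4 | (2R,3R)-4-oxo-2-phenyl-3,4-dihydro-2H-chromene-3,5,7-triyl tris[(2S)-2-methylbutanoate] | CC[C@H](C)C(=O)O[C@H]1C(=O)c2c(OC(=O)[C@@H](C)CC)cc(OC(=O)[C@@H](C)CC)cc2O[C@@H]1c1ccccc1
F5 | step 1 | 1-[2,4,6-tris(benzyloxy)phenyl]ethan-1-one | CC(=O)c1c(OCc2ccccc2)cc(OCc2ccccc2)cc1OCc1ccccc1
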